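**Strategy**

The plan rests on opening the 2,3,4-trimethylcyclohexanone ring across two bonds at once: the ring CH2–CH(CH3) bond (C5–C4) and the bond from the α-CH(CH3) to the quaternary carbon (C2–C3). This leaves a four-carbon diene (C5, C6, C1, C2; C1 as enol ether) and the C3=C4 alkene of tiglic aldehyde. One catalytic enantioselective Diels–Alder reaction forms both bonds and all three ring stereocentres; it exploits the contiguous methyl-bearing C2–C3–C4 triad beside the C1 carbonyl. The precursor diene, (Z)-2-(phenylthio)-3-(silyloxy)penta-1,3-diene, carries a removable sulfur that steers the regiochemistry. Homologation, Nozaki–Hiyama–Kishi union with an aryl vinyl iodide and late oxidation of the chlororesorcinol to the hydroxyquinone finish the route.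

Key step: step 3

Assumption: the sense of induction in steps 3 and 10 is assigned from the accepted transition-state models of these catalyst classes; the antipodal catalyst or ligand would be used if the sense proved opposite.

Remarks: compound 22 is a mixture of epimers at the sulfur-bearing carbon, which is removed in step 12; cyclopentadienyl ligands are written as σ-bonded rings or as ions in SMILES.

**Route**

Step 1
Reactants: 1 phenyl vinyl sulfide; 2 N-methoxy-N-methylpropanamide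
Product: 5 2-(phenylsulfanyl)pent-1-en-3-one, via 1-(phenylsulfanyl)ethenyllithium 3 (not isolated), via lithium hemiaminal alkoxide 4 (not isolated)
Conditions: s-BuLi, TMEDA, THF, −78 °C; then 2, −78 → 0 °C; H2O
Reagents that add atoms: none
Why: α-lithiation of the vinyl sulfide gives a sulfur-stabilised vinyl anion, and acylation with the N-methoxy-N-methylamide stops at the chelated tetrahedral adduct, so the enone is released only on work-up.

Step 2
Reactants: 5 2-(phenylsulfanyl)pent-1-en-3-one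
Product: 6 (3Z)-2-(phenylsulfanyl)-3-(triisopropylsilyloxy)penta-1,3-diene
Conditions: TIPSOTf, Et3N, CH2Cl2, 0 °C
Reagents that add atoms: triisopropylsilyl trifluoromethanesulfonate, CC(C)[Si](C(C)C)(C(C)C)OS(=O)(=O)C(F)(F)F
Why: soft enolisation of the ethyl ketone (silyl triflate/amine) should give mainly the (Z)-silyl enol ether, in which the terminal methyl is on the outside of the s-cis diene; any (E)-isomer is unreactive as a diene.

Step 3
Reactants: 6 (3Z)-2-(phenylsulfanyl)-3-(triisopropylsilyloxy)penta-1,3-diene; 7 (E)-2-methylbut-2-enal (tiglic aldehyde)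
Product: 8 (1S,2S,6R)-1,2,6-trimethyl-4-(phenylsulfanyl)-3-(triisopropylsilyloxy)cyclohex-3-ene-1-carbaldehyde
Conditions: (S)-3,3-diphenyl-1-(2-methylphenyl)tetrahydro-1H,3H-pyrrolo[1,2-c][1,3,2]oxazaborole·HNTf2 (20 mol %), CH2Cl2, −78 → −40 °C
Reagents that add atoms: none
Why: A Lewis-acid-catalysed, asynchronous normal-demand Diels–Alder reaction of the boron-bound s-trans enal; the closest known types are oxazaborolidinium-catalysed cycloadditions of α-substituted enals with 2-silyloxydienes and sulfur-directed cycloadditions of 2-alkoxy-3-(arylthio)butadienes. The cyclohexene ring is closed by intermolecular [4+2] cycloaddition, suprafacial on both partners, forming C5–C6 (diene CH2 to enal β-carbon) and C1–C2 (quaternary carbon to the CH(CH3) terminus) in one operation. The needed regiochemistry is opposite to what the silyloxy group alone would direct; the phenylthio group on the neighbouring diene carbon makes the CH2 terminus the nucleophilic end, the terminal methyl reinforces this ("ortho" rule), and the congested C1–C2 bond forms second. The cis relation of the C1 and C6 methyls follows stereospecifically from the (E)-geometry of 7. The C2 methyl (outside on the (Z)-enol ether) ends cis to the formyl group through the endo transition state. For the absolute configuration, the (S)-catalyst is predicted to shield the rear face of the coordinated enal with a phenyl group, so the diene should add to the Cα-Re face and give (1S,2S,6R).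

Step 4
Reactants: 8 (1S,2S,6R)-1,2,6-trimethyl-4-(phenylsulfanyl)-3-(triisopropylsilyloxy)cyclohex-3-ene-1-carbaldehyde
Product: 9 {[(4R,5S,6S)-5-ethynyl-4,5,6-trimethyl-2-(phenylsulfanyl)cyclohex-1-en-1-yl]oxy}triisopropylsilane
Conditions: dimethyl (1-diazo-2-oxopropyl)phosphonate, K2CO3, MeOH, 0 °C → rt
Reagents that add atoms: dimethyl (1-diazo-2-oxopropyl)phosphonate, CC(=O)C(=[N+]=[N-])P(=O)(OC)OC
Why: Seyferth–Gilbert homologation of an aldehyde that has no α-hydrogen, so nothing can epimerise, and the TIPS enol ether should survive K2CO3/MeOH.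

Step 5
Reactants: 9 {[(4R,5S,6S)-5-ethynyl-4,5,6-trimethyl-2-(phenylsulfanyl)cyclohex-1-en-1-yl]oxy}triisopropylsilane
Product: 11 2-[(1S,2S,6R)-1,2,6-trimethyl-4-(phenylsulfanyl)-3-(triisopropylsilyloxy)cyclohex-3-en-1-yl]acetaldehyde, via alkenyl(dicyclohexyl)borane 10 (not isolated)
Conditions: Cy2BH, THF, 0 °C → rt; then Me3NO·2H2O, 50 °C
Reagents that add atoms: trimethylamine N-oxide, C[N+](C)(C)[O-]
Why: anti-Markovnikov hydroboration of the terminal alkyne with a bulky dialkylborane and amine-oxide oxidation of the alkenylborane should give the aldehyde without touching the sulfide or the tetrasubstituted enol ether.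

Step 6
Reactants: 12 orcinol (5-methylbenzene-1,3-diol)
Product: 13 4-chloro-5-methylbenzene-1,3-diol
Conditions: SO2Cl2 (1.0 equiv), Et2O, 0 °C
Reagents that add atoms: sulfuryl chloride, ClS(Cl)(=O)=O
Why: electrophilic aromatic chlorination at the position ortho/para to the two hydroxyl groups, with one equivalent to limit over-chlorination.

Step 7
Reactants: 13 4-chloro-5-methylbenzene-1,3-diol
Product: 14 2-chloro-1,5-bis(methoxymethoxy)-3-methylbenzene
Conditions: MOMCl, iPr2NEt, CH2Cl2, 0 °C → rt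
Reagents that add atoms: chloromethyl methyl ether, COCCl
Why: O-alkylation to the bis-MOM ether, which protects the phenols and directs the metalation of the next step.

Step 8
Reactants: 14 2-chloro-1,5-bis(methoxymethoxy)-3-methylbenzene; 15 1-bromobut-2-yne
Product: 17 2-(but-2-yn-1-yl)-4-chloro-1,3-bis(methoxymethoxy)-5-methylbenzene, via aryllithium 16 (not isolated)
Conditions: n-BuLi, THF, 0 °C; then 15, −78 °C → rt
Reagents that add atoms: none
Why: directed ortho-metalation at the position flanked by both OMOM groups, then SN2 alkylation of the aryllithium with the primary propargylic bromide.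

Step 9
Reactants: 17 2-(but-2-yn-1-yl)-4-chloro-1,3-bis(methoxymethoxy)-5-methylbenzene
Product: 19 2-chloro-4-[(2E)-3-iodobut-2-en-1-yl]-3,5-bis(methoxymethoxy)-1-methylbenzene, via alkenylzirconocene chloride 18 (not isolated)
Conditions: Cp2Zr(H)Cl (2 equiv), THF, 50 °C; then I2, 0 °C
Reagents that add atoms: iodine, II
Why: syn-hydrozirconation with equilibration under excess hydride should place zirconium on the less hindered, methyl-bearing alkyne carbon, and iodinolysis with retention gives the (E)-iodide.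

Step 10
Reactants: 11 2-[(1S,2S,6R)-1,2,6-trimethyl-4-(phenylsulfanyl)-3-(triisopropylsilyloxy)cyclohex-3-en-1-yl]acetaldehyde; 19 2-chloro-4-[(2E)-3-iodobut-2-en-1-yl]-3,5-bis(methoxymethoxy)-1-methylbenzene
Product: 21 (2S,3E)-5-[3-chloro-2,6-bis(methoxymethoxy)-4-methylphenyl]-3-methyl-1-[(1S,2S,6R)-1,2,6-trimethyl-4-(phenylsulfanyl)-3-(triisopropylsilyloxy)cyclohex-3-en-1-yl]pent-3-en-2-ol, via alkenylchromium dichloride 20 (not isolated)
Conditions: CrCl2 (4 equiv), N-[2-(4-isopropyl-4,5-dihydrooxazol-2-yl)-6-methylphenyl]methanesulfonamide (Re-face-directing enantiomer), Et3N, NiCl2 (10 mol %), THF, rt; aq. work-up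
Reagents that add atoms: none
Why: Nozaki–Hiyama–Kishi coupling, in which the alkenylchromium adds only to the aldehyde with retention of alkene geometry, and the chiral sulfonamide ligand on chromium should direct addition to the Re face to set the (S)-carbinol.

Step 11
Reactants: 21 (2S,3E)-5-[3-chloro-2,6-bis(methoxymethoxy)-4-methylphenyl]-3-methyl-1-[(1S,2S,6R)-1,2,6-trimethyl-4-(phenylsulfanyl)-3-(triisopropylsilyloxy)cyclohex-3-en-1-yl]pent-3-en-2-ol
Product: 22 (2S,3S,4R)-3-{(2S,3E)-5-[3-chloro-2,6-bis(methoxymethoxy)-4-methylphenyl]-2-hydroxy-3-methylpent-3-en-1-yl}-2,3,4-trimethyl-6-(phenylsulfanyl)cyclohexan-1-one (C6 epimers)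
Conditions: TBAF, AcOH, THF, 0 °C
Reagents that add atoms: none
Why: fluoride cleavage of the silyl enol ether, buffered so that the enolate is protonated at once at the sulfur-bearing carbon and the C2 stereocentre on the other side of the ketone is not touched.

Step 12
Reactants: 22 (2S,3S,4R)-3-{(2S,3E)-5-[3-chloro-2,6-bis(methoxymethoxy)-4-methylphenyl]-2-hydroxy-3-methylpent-3-en-1-yl}-2,3,4-trimethyl-6-(phenylsulfanyl)cyclohexan-1-one
Product: 23 (2S,3S,4R)-3-{(2S,3E)-5-[3-chloro-2,6-bis(methoxymethoxy)-4-methylphenyl]-2-hydroxy-3-methylpent-3-en-1-yl}-2,3,4-trimethylcyclohexan-1-one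
Conditions: SmI2 (2.5 equiv), THF/MeOH, −78 °C
Reagents that add atoms: none
Why: reductive cleavage of an α-heterosubstituted ketone by two single-electron transfers; the regiodefined samarium enolate is protonated at C6 by MeOH, so C2 should keep its configuration.

Step 13
Reactants: 23 (2S,3S,4R)-3-{(2S,3E)-5-[3-chloro-2,6-bis(methoxymethoxy)-4-methylphenyl]-2-hydroxy-3-methylpent-3-en-1-yl}-2,3,4-trimethylcyclohexan-1-one
Product: 25 (2S,3S,4R)-3-[(2S,3E)-5-(3-chloro-2,6-dihydroxy-4-methylphenyl)-2-hydroxy-3-methylpent-3-en-1-yl]-2,3,4-trimethylcyclohexan-1-one, via tris(trimethylsilyl) ether 24 (not isolated)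
Conditions: TMSOTf, 2,2′-bipyridyl, CH2Cl2, 0 °C; then H2O
Reagents that add atoms: none
Why: near-neutral acetal cleavage in which the silyl triflate/bipyridyl pair converts aryl MOM ethers into aryl silyl ethers that hydrolyse on work-up, chosen to spare the allylic alcohol and the α-stereocentre.

Step 14
Reactants: 25 (2S,3S,4R)-3-[(2S,3E)-5-(3-chloro-2,6-dihydroxy-4-methylphenyl)-2-hydroxy-3-methylpent-3-en-1-yl]-2,3,4-trimethylcyclohexan-1-one
Product: 26 2-chloro-5-hydroxy-6-{(2E,4S)-4-hydroxy-3-methyl-5-[(1S,2S,6R)-1,2,6-trimethyl-3-oxocyclohexyl]pent-2-en-1-yl}-3-methylcyclohexa-2,5-diene-1,4-dione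
Conditions: (KSO3)2NO, KH2PO4 buffer, acetone/H2O, rt
Reagents that add atoms: potassium nitrosodisulfonate (KSO3)2NO, [K+].[K+].[O]N(S(=O)(=O)[O-])S(=O)(=O)[O-]
Why: Teuber oxidation, in which the nitroxyl radical oxidises the only free ring position (para to one hydroxyl) of the resorcinol to the 2-hydroxy-1,4-benzoquinone under buffered conditions.

**Compound list**

1 | phenyl vinyl sulfide | C=CSc1ccccc1 | starting material
2 | N-methoxy-N-methylpropanamide | CCC(=O)N(C)OC | starting material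
3 | 1-(phenylsulfanyl)ethenyllithium (not isolated) | [Li]C(=C)Sc1ccccc1 | intermediate
4 | lithium 3-[methoxy(methyl)amino]-2-(phenylsulfanyl)pent-1-en-3-olate (racemic, not isolated) | CCC(O[Li])(N(C)OC)C(=C)Sc1ccccc1 | intermediate
5 | 2-(phenylsulfanyl)pent-1-en-3-one | CCC(=O)C(=C)Sc1ccccc1 | intermediate
6 | (3Z)-2-(phenylsulfanyl)-3-(triisopropylsilyloxy)penta-1,3-diene | C/C=C(O[Si](C(C)C)(C(C)C)C(C)C)/C(Sc1ccccc1)=C | intermediate
7 | (E)-2-methylbut-2-enal | C/C=C(\C)C=O | starting material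
8 | (1S,2S,6R)-1,2,6-trimethyl-4-(phenylsulfanyl)-3-(triisopropylsilyloxy)cyclohex-3-ene-1-carbaldehyde | O=C[C@@]1(C)[C@H](C)CC(Sc2ccccc2)=C(O[Si](C(C)C)(C(C)C)C(C)C)[C@H]1C | intermediate
9 | {[(4R,5S,6S)-5-ethynyl-4,5,6-trimethyl-2-(phenylsulfanyl)cyclohex-1-en-1-yl]oxy}triisopropylsilane | C#C[C@@]1(C)[C@H](C)CC(Sc2ccccc2)=C(O[Si](C(C)C)(C(C)C)C(C)C)[C@H]1C | intermediate
10 | dicyclohexyl[(E)-2-{(1R,2S,6R)-1,2,6-trimethyl-4-(phenylsulfanyl)-3-(triisopropylsilyloxy)cyclohex-3-en-1-yl}ethenyl]borane (not isolated) | B(C2CCCCC2)(C3CCCCC3)/C=C/[C@@]1(C)[C@H](C)CC(Sc4ccccc4)=C(O[Si](C(C)C)(C(C)C)C(C)C)[C@H]1C | intermediate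
11 | 2-[(1S,2S,6R)-1,2,6-trimethyl-4-(phenylsulfanyl)-3-(triisopropylsilyloxy)cyclohex-3-en-1-yl]acetaldehyde | O=CC[C@@]1(C)[C@H](C)CC(Sc2ccccc2)=C(O[Si](C(C)C)(C(C)C)C(C)C)[C@H]1C | intermediate
12 | orcinol (5-methylbenzene-1,3-diol) | Cc1cc(O)cc(O)c1 | starting material
13 | 4-chloro-5-methylbenzene-1,3-diol | Cc1cc(O)cc(O)c1Cl | intermediate
14 | 2-chloro-1,5-bis(methoxymethoxy)-3-methylbenzene | Cc1cc(OCOC)cc(OCOC)c1Cl | intermediate
15 | 1-bromobut-2-yne | CC#CCBr | starting material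
16 | [3-chloro-2,6-bis(methoxymethoxy)-4-methylphenyl]lithium (not isolated) | Cc1cc(OCOC)c([Li])c(OCOC)c1Cl | intermediate
17 | 2-(but-2-yn-1-yl)-4-chloro-1,3-bis(methoxymethoxy)-5-methylbenzene | CC#CCc1c(OCOC)cc(C)c(Cl)c1OCOC | intermediate
18 | chlorobis(cyclopentadienyl){(2E)-4-[3-chloro-2,6-bis(methoxymethoxy)-4-methylphenyl]but-2-en-2-yl}zirconium (not isolated) | C/C([Zr](Cl)(C1C=CC=C1)C1C=CC=C1)=C\Cc1c(OCOC)cc(C)c(Cl)c1OCOC | intermediate
19 | 2-chloro-4-[(2E)-3-iodobut-2-en-1-yl]-3,5-bis(methoxymethoxy)-1-methylbenzene | C/C(I)=C\Cc1c(OCOC)cc(C)c(Cl)c1OCOC | intermediate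
20 | dichloro{(2E)-4-[3-chloro-2,6-bis(methoxymethoxy)-4-methylphenyl]but-2-en-2-yl}chromium (not isolated) | C/C([Cr](Cl)Cl)=C\Cc1c(OCOC)cc(C)c(Cl)c1OCOC | intermediate
21 | (2S,3E)-5-[3-chloro-2,6-bis(methoxymethoxy)-4-methylphenyl]-3-methyl-1-[(1S,2S,6R)-1,2,6-trimethyl-4-(phenylsulfanyl)-3-(triisopropylsilyloxy)cyclohex-3-en-1-yl]pent-3-en-2-ol | COCOc1cc(C)c(Cl)c(OCOC)c1C/C=C(\C)[C@@H](O)C[C@@]2(C)[C@H](C)CC(Sc3ccccc3)=C(O[Si](C(C)C)(C(C)C)C(C)C)[C@H]2C | intermediate
22 | (2S,3S,4R)-3-{(2S,3E)-5-[3-chloro-2,6-bis(methoxymethoxy)-4-methylphenyl]-2-hydroxy-3-methylpent-3-en-1-yl}-2,3,4-trimethyl-6-(phenylsulfanyl)cyclohexan-1-one (C6 epimers) | COCOc1cc(C)c(Cl)c(OCOC)c1C/C=C(\C)[C@@H](O)C[C@@]2(C)[C@H](C)CC(Sc3ccccc3)C(=O)[C@H]2C | intermediate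
23 | (2S,3S,4R)-3-{(2S,3E)-5-[3-chloro-2,6-bis(methoxymethoxy)-4-methylphenyl]-2-hydroxy-3-methylpent-3-en-1-yl}-2,3,4-trimethylcyclohexan-1-one | COCOc1cc(C)c(Cl)c(OCOC)c1C/C=C(\C)[C@@H](O)C[C@@]2(C)[C@H](C)CCC(=O)[C@H]2C | intermediate
24 | tris(trimethylsilyl) ether of 25 (two aryl and one allylic OSiMe3, not isolated) | C[Si](C)(C)Oc1cc(C)c(Cl)c(O[Si](C)(C)C)c1C/C=C(\C)[C@@H](O[Si](C)(C)C)C[C@@]2(C)[C@H](C)CCC(=O)[C@H]2C | intermediate
25 | (2S,3S,4R)-3-[(2S,3E)-5-(3-chloro-2,6-dihydroxy-4-methylphenyl)-2-hydroxy-3-methylpent-3-en-1-yl]-2,3,4-trimethylcyclohexan-1-one | Cc1cc(O)c(C/C=C(\C)[C@@H](O)C[C@@]2(C)[C@H](C)CCC(=O)[C@H]2C)c(O)c1Cl | intermediate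
26 | 2-chloro-5-hydroxy-6-{(2E,4S)-4-hydroxy-3-methyl-5-[(1S,2S,6R)-1,2,6-trimethyl-3-oxocyclohexyl]pent-2-en-1-yl}-3-methylcyclohexa-2,5-diene-1,4-dione | CC1=C(Cl)C(=O)C(C/C=C(\C)[C@@H](O)C[C@@]2(C)[C@H](C)CCC(=O)[C@H]2C)=C(O)C1=O | target

**Step count**

Total steps: 14. Longest linear sequence: 10 (steps 1–5 and 10–14); steps 6–9 make the aryl vinyl iodide.

**Steps most likely to fail**

1. Step 3. What may go wrong: loss of regiocontrol if the silyloxy-directed orientation competes with the sulfur-directed one, desilylation of the diene by the cationic catalyst, or weak facial discrimination. Fallback: setting out from 6 and 7, the cycloaddition is run without a chiral catalyst (Me2AlCl, CH2Cl2, −78 °C), a Lewis-acid regime expected to keep sulfur control and the endo mode, to give the racemic aldehyde F1. Condensation with (1R,2R)-N,N′-dimethyl-1,2-diphenylethane-1,2-diamine (Et2O, 4 Å molecular sieves) gives two diastereomeric imidazolidines, the aminal of the (1S,2S,6R) aldehyde F2 and the aminal of its enantiomer F3, which are separated by chromatography. Brief two-phase hydrolysis of F2 (dilute aqueous HCl, Et2O, 0 °C) returns enantiopure 8, where the route is rejoined.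

2. Step 10. What may go wrong: poor facial selectivity, because the aldehyde carries only a remote quaternary centre and ligand control may be weak, giving a mixture of carbinol epimers. Fallback: setting out from 11 and 19, the coupling is run without chiral ligand (CrCl2, NiCl2 cat., DMSO, rt) to give the mixture of carbinol epimers F4. Dess–Martin oxidation (NaHCO3, CH2Cl2) gives the enone F5, whose ring ketone is still masked as the silyl enol ether. Corey–Bakshi–Shibata reduction with the (R)-2-methyl-oxazaborolidine and catecholborane (toluene, −78 °C), with the alkenyl group as the large substituent, should give the (S)-alcohol and comes back to the route at 21.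

3. Step 13. What may go wrong: ionisation of the allylic alcohol, or enol silylation with epimerisation at C2, during acetal cleavage on the fully assembled molecule. Fallback: setting out from 19, the MOM groups are removed at this robust stage (HCl, MeOH, 40 °C) to give the iodo-resorcinol F6, which is silylated (TBSCl, imidazole, DMF) to the bis(silyl ether) F7. Coupling with 11 under the conditions of step 10, through the alkenylchromium F8, gives the allylic alcohol F9. TBAF/AcOH then removes the enol TIPS group and both aryl TBS groups in one operation to give the α-phenylthio ketone F10, and SmI2 as in step 12 comes back to the route at 25.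

**Further compounds**

F1 | step 3 | racemic 1,2,6-trimethyl-4-(phenylsulfanyl)-3-(triisopropylsilyloxy)cyclohex-3-ene-1-carbaldehyde (1:1 mixture of 8 and its enantiomer) | O=C[C@@]1(C)[C@H](C)CC(Sc2ccccc2)=C(O[Si](C(C)C)(C(C)C)C(C)C)[C@H]1C.O=C[C@]1(C)[C@@H](C)CC(Sc2ccccc2)=C(O[Si](C(C)C)(C(C)C)C(C)C)[C@@H]1C
F2 | step 3 | (4R,5R)-1,3-dimethyl-4,5-diphenyl-2-[(1S,2S,6R)-1,2,6-trimethyl-4-(phenylsulfanyl)-3-(triisopropylsilyloxy)cyclohex-3-en-1-yl]imidazolidine | CN1C([C@@]2(C)[C@H](C)CC(Sc3ccccc3)=C(O[Si](C(C)C)(C(C)C)C(C)C)[C@H]2C)N(C)[C@H](c4ccccc4)[C@H]1c5ccccc5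
F3 | step 3 | (4R,5R)-1,3-dimethyl-4,5-diphenyl-2-[(1R,2R,6S)-1,2,6-trimethyl-4-(phenylsulfanyl)-3-(triisopropylsilyloxy)cyclohex-3-en-1-yl]imidazolidine | CN1C([C@]2(C)[C@@H](C)CC(Sc3ccccc3)=C(O[Si](C(C)C)(C(C)C)C(C)C)[C@@H]2C)N(C)[C@H](c4ccccc4)[C@H]1c5ccccc5
F4 | step 10 | (3E)-5-[3-chloro-2,6-bis(methoxymethoxy)-4-methylphenyl]-3-methyl-1-[(1S,2S,6R)-1,2,6-trimethyl-4-(phenylsulfanyl)-3-(triisopropylsilyloxy)cyclohex-3-en-1-yl]pent-3-en-2-ol (both C2 epimers) | COCOc1cc(C)c(Cl)c(OCOC)c1C/C=C(\C)C(O)C[C@@]2(C)[C@H](C)CC(Sc3ccccc3)=C(O[Si](C(C)C)(C(C)C)C(C)C)[C@H]2C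
F5 | step 10 | (3E)-5-[3-chloro-2,6-bis(methoxymethoxy)-4-methylphenyl]-3-methyl-1-[(1S,2S,6R)-1,2,6-trimethyl-4-(phenylsulfanyl)-3-(triisopropylsilyloxy)cyclohex-3-en-1-yl]pent-3-en-2-one | COCOc1cc(C)c(Cl)c(OCOC)c1C/C=C(\C)C(=O)C[C@@]2(C)[C@H](C)CC(Sc3ccccc3)=C(O[Si](C(C)C)(C(C)C)C(C)C)[C@H]2C
F6 | step 13 | 4-chloro-2-[(2E)-3-iodobut-2-en-1-yl]-5-methylbenzene-1,3-diol | C/C(I)=C\Cc1c(O)cc(C)c(Cl)c1O
F7 | step 13 | 1,3-bis(tert-butyldimethylsilyloxy)-4-chloro-2-[(2E)-3-iodobut-2-en-1-yl]-5-methylbenzene | C/C(I)=C\Cc1c(O[Si](C)(C)C(C)(C)C)cc(C)c(Cl)c1O[Si](C)(C)C(C)(C)C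
F8 | step 13 | dichloro{(2E)-4-[2,6-bis(tert-butyldimethylsilyloxy)-3-chloro-4-methylphenyl]but-2-en-2-yl}chromium | C/C([Cr](Cl)Cl)=C\Cc1c(O[Si](C)(C)C(C)(C)C)cc(C)c(Cl)c1O[Si](C)(C)C(C)(C)C
F9 | step 13 | (2S,3E)-5-[2,6-bis(tert-butyldimethylsilyloxy)-3-chloro-4-methylphenyl]-3-methyl-1-[(1S,2S,6R)-1,2,6-trimethyl-4-(phenylsulfanyl)-3-(triisopropylsilyloxy)cyclohex-3-en-1-yl]pent-3-en-2-ol | CC(C)(C)[Si](C)(C)Oc1cc(C)c(Cl)c(O[Si](C)(C)C(C)(C)C)c1C/C=C(\C)[C@@H](O)C[C@@]2(C)[C@H](C)CC(Sc3ccccc3)=C(O[Si](C(C)C)(C(C)C)C(C)C)[C@H]2C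
F10 | step 13 | (2S,3S,4R)-3-[(2S,3E)-5-(3-chloro-2,6-dihydroxy-4-methylphenyl)-2-hydroxy-3-methylpent-3-en-1-yl]-2,3,4-trimethyl-6-(phenylsulfanyl)cyclohexan-1-one (C6 epimers) | Cc1cc(O)c(C/C=C(\C)[C@@H](O)C[C@@]2(C)[C@H](C)CC(Sc3ccccc3)C(=O)[C@H]2C)c(O)c1Cl
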